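**Strategy.** Both chroman units are cut back to one (2S)-flavanone whose ring C is closed at C2–C3. The key step is an enantioselective dirhodium-carbenoid insertion. The diazo carbon (C3) of a gallacetophenone-derived 2-(4-silyloxybenzyloxy)aryl diazomethyl ketone inserts into the benzylic ether C2–H bond, which is activated by O1 and by ring B. One operation thus forms C2–C3, closes the pyran ring and sets C2. In the derived flav-3-ene, C2 then controls C3 and C4: Woodward (wet) and Prévost (dry) iodine–silver carboxylate dioxygenations give the 3,4-cis (4R) and 3,4-trans (4S) diols. A Miyaura–Suzuki union at C6–C6' and desilylation finish the route.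

Key step: step 5

**Remarks and assumptions**
- Chroman numbering is used (O1, C2, C3, C4, C4a, C5–C8, C8a). Ring A is the benzo ring, ring C the pyran ring, ring B the 4-oxyphenyl ring. TBS = tert-butyldimethylsilyl, TBSO = tert-butyldimethylsilyloxy.
- The change of the C2 descriptor from S (8–10) to R (11–19) reflects only the changed CIP rank of C3. The spatial arrangement at C2 is the same throughout.
- Assumption: alcohol 4 is taken as commercially available.
- The sense of induction of Rh2(PTTL)4, dirhodium tetrakis[N-phthaloyl-tert-leucinate], is to be checked in a first run.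

**Route**

Step 1
Reactants: 1 gallacetophenone, 1-(2,3,4-trihydroxyphenyl)ethan-1-one
Product: 2 1-[3,4-bis(TBSO)-2-hydroxyphenyl]ethan-1-one
Conditions: TBSCl (2.2 equiv), imidazole, DMF, 0 °C to rt
Reagents that add atoms: tert-butyldimethylsilyl chloride, CC(C)(C)[Si](C)(C)Cl
Why: Silyl ether formation should spare the 2-OH, which is hydrogen-bonded to the acetyl carbonyl and flanked on both sides, so that only the 3- and 4-OH are silylated.

Step 2
Reactants: 2 1-[3,4-bis(TBSO)-2-hydroxyphenyl]ethan-1-one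
Product: 3 1-[5-bromo-3,4-bis(TBSO)-2-hydroxyphenyl]ethan-1-one
Conditions: NBS (1.05 equiv), MeCN, 0 °C, dark
Reagents that add atoms: N-bromosuccinimide, O=C1CCC(=O)N1Br
Why: Electrophilic aromatic bromination should go to C5 (later C6 of the chroman), which is para to the free phenol, ortho to the 4-silyloxy group and meta to the acetyl group.

Step 3
Reactants: 3 1-[5-bromo-3,4-bis(TBSO)-2-hydroxyphenyl]ethan-1-one; 4 [4-(TBSO)phenyl]methanol
Product: 5 1-[5-bromo-3,4-bis(TBSO)-2-{[4-(TBSO)phenyl]methoxy}phenyl]ethan-1-one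
Conditions: PPh3, DIAD, THF, 0 °C to rt
Reagents that add atoms: none
Why: Mitsunobu etherification installs the O1–C2 bond under neutral conditions, which avoids a free phenoxide next to the 3-silyl ether and hence silyl migration.

Step 4
Reactants: 5 1-[5-bromo-3,4-bis(TBSO)-2-{[4-(TBSO)phenyl]methoxy}phenyl]ethan-1-one
Product: 7 1-[5-bromo-3,4-bis(TBSO)-2-{[4-(TBSO)phenyl]methoxy}phenyl]-2-diazoethan-1-one, via trifluoroacetyl diketone 6 (not isolated)
Conditions: LiHMDS, THF, −78 °C, then CF3CO2CH2CF3; then MsN3, Et3N, H2O, MeCN, rt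
Reagents that add atoms: methanesulfonyl azide, CS(=O)(=O)N=[N+]=[N-]
Why: Deacylative (Regitz-type) diazo transfer should work because the kinetic methyl ketone enolate is trifluoroacetylated and the activated diketone then takes up N2 from the sulfonyl azide with loss of the trifluoroacetyl group as its sulfonamide.

Step 5
Reactants: 7 1-[5-bromo-3,4-bis(TBSO)-2-{[4-(TBSO)phenyl]methoxy}phenyl]-2-diazoethan-1-one
Product: 8 (2S)-6-bromo-7,8-bis(TBSO)-2-[4-(TBSO)phenyl]-2,3-dihydro-4H-chromen-4-one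
Conditions: Rh2(PTTL)4 (1–2 mol %, used as whichever enantiomer delivers (2S)-8), toluene, −20 °C to rt, slow addition of 7
Reagents that add atoms: none
Why: Loss of N2 gives an electrophilic dirhodium carbenoid at C3, which inserts through a concerted, hydride-transfer-like three-centre transition state into one C2–H bond of the benzylic ether and so forms the C2–C3 bond directly. The closest known reaction type is the intramolecular carbenoid C–H insertion of 2-alkoxyaryl diazoketones to chroman-4-ones under chiral dirhodium carboxylate catalysis. Ring C closes in the 1,6-insertion mode through a six-membered chair-like transition state with the 4-silyloxyphenyl group pseudo-equatorial. The new stereocenter C2 is set by the chiral carboxylate ligands, which distinguish the two enantiotopic C2 hydrogens; this is pure catalyst control, since 7 has no stereocenter. The step needs chemoselectivity for C–H insertion over carbenoid capture by O1 (oxonium ylide and benzyl shift to a benzofuranone) and over addition to ring B. This should be secured because the C2–H bond is the most hydridic in 7 (benzylic, alpha to oxygen, para-silyloxy stabilised), O1 is a weak donor conjugated to the acyl-bearing ring and shielded by the C8 silyl ether, and no competing 1,5 C–H bond exists.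

Step 6
Reactants: 8 (2S)-6-bromo-7,8-bis(TBSO)-2-[4-(TBSO)phenyl]-2,3-dihydro-4H-chromen-4-one
Product: 9 (2S,4S)-6-bromo-7,8-bis(TBSO)-2-[4-(TBSO)phenyl]-3,4-dihydro-2H-chromen-4-ol
Conditions: NaBH4, MeOH/THF, 0 °C
Reagents that add atoms: none
Why: Hydride reduction of the flavanone carbonyl by axial attack should give the 2,4-cis alcohol (the C4 configuration is lost again in step 7), and the cold, short reaction avoids enolate-driven ring opening that would racemise C2.

Step 7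
Reactants: 9 (2S,4S)-6-bromo-7,8-bis(TBSO)-2-[4-(TBSO)phenyl]-3,4-dihydro-2H-chromen-4-ol
Product: 10 (2S)-6-bromo-7,8-bis(TBSO)-2-[4-(TBSO)phenyl]-2H-chromene
Conditions: Burgess reagent, toluene, 60 °C, dark
Reagents that add atoms: none
Why: Burgess dehydration (syn-elimination through the sulfamate ester) should give the C3=C4 alkene under neutral conditions that neither touch C2 nor cause the acid-induced disproportionation of flavenes.

Step 8
Reactants: 10 (2S)-6-bromo-7,8-bis(TBSO)-2-[4-(TBSO)phenyl]-2H-chromene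
Product: 13 (2R,3R,4R)-6-bromo-7,8-bis(TBSO)-2-[4-(TBSO)phenyl]chromane-3,4-diol, via trans-iodo acetate 11 (not isolated), via cis-hydroxy acetate 12 (not isolated)
Conditions: I2, AgOAc, AcOH, rt, dark; then H2O, 60 °C; then DIBAL-H, CH2Cl2, −78 °C
Reagents that add atoms: silver acetate, CC(=O)[O-].[Ag+]
Why: In this Woodward cis-hydroxylation iodine should add to C3 anti to the C2 aryl group and acetate to benzylic C4, after which silver-assisted displacement of iodide by the neighbouring acetate gives a cis-fused acetoxonium ion on the aryl face that water opens at its central carbon, so that both new C–O bonds (3R and 4R) end cis to the C2 aryl group before DIBAL-H removes the acetate without touching the aryl silyl ethers.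

Step 9
Reactants: 10 (2S)-6-bromo-7,8-bis(TBSO)-2-[4-(TBSO)phenyl]-2H-chromene
Product: 16 (2R,3R,4S)-6-bromo-7,8-bis(TBSO)-2-[4-(TBSO)phenyl]chromane-3,4-diol, via trans-iodo benzoate 14 (not isolated), via trans-dibenzoate 15 (not isolated)
Conditions: I2, PhCO2Ag, benzene, rt to 80 °C, dark; then DIBAL-H, CH2Cl2, −78 °C
Reagents that add atoms: silver benzoate, O=C([O-])c1ccccc1.[Ag+]
Why: In this Prévost reaction the same cis-fused acyloxonium ion should form on the aryl face, but under dry conditions a second benzoate opens it with inversion at the benzylic C4, so that C3–O stays cis to the C2 aryl group (3S) and C4–O ends trans (4S) before DIBAL-H removes both benzoates.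

Step 10
Reactants: 16 (2R,3R,4S)-6-bromo-7,8-bis(TBSO)-2-[4-(TBSO)phenyl]chromane-3,4-diol; 13 (2R,3R,4R)-6-bromo-7,8-bis(TBSO)-2-[4-(TBSO)phenyl]chromane-3,4-diol
Product: 18 (2R,2'R,3R,3'R,4R,4'S)-7,7',8,8'-tetrakis(TBSO)-2,2'-bis[4-(TBSO)phenyl]-[6,6'-bichromane]-3,3',4,4'-tetrol, via pinacol boronate 17 (not isolated)
Conditions: B2pin2 (1.05 equiv), Pd(OAc)2, SPhos, KOAc, dioxane, 80 °C; then 13, K3PO4, H2O, 80 °C
Reagents that add atoms: none
Why: One-pot Miyaura borylation and Suzuki–Miyaura coupling should join the two C6 positions because the SPhos-ligated palladium catalyst tolerates free alcohols and couples ortho-oxygenated, electron-rich aryl partners, and no stereocenter is involved.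

Step 11
Reactants: 18 (2R,2'R,3R,3'R,4R,4'S)-7,7',8,8'-tetrakis(TBSO)-2,2'-bis[4-(TBSO)phenyl]-[6,6'-bichromane]-3,3',4,4'-tetrol
Product: 19 (2R,2'R,3R,3'R,4R,4'S)-2,2'-bis(4-hydroxyphenyl)-[6,6'-bichromane]-3,3',4,4',7,7',8,8'-octol (CNP0121763.1)
Conditions: TBAF, AcOH (1:1), THF, 0 °C to rt, argon
Reagents that add atoms: none
Why: Acetic-acid-buffered fluoride should cleave the six aryl silyl ethers under near-neutral, non-reductive and non-acidic conditions, which the ionisable benzylic C4–OH groups and the catechols should survive.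

**Compound list**

1 | gallacetophenone, 1-(2,3,4-trihydroxyphenyl)ethan-1-one | CC(=O)c1ccc(O)c(O)c1O | starting material
2 | 1-[3,4-bis(TBSO)-2-hydroxyphenyl]ethan-1-one | CC(=O)c1ccc(O[Si](C)(C)C(C)(C)C)c(O[Si](C)(C)C(C)(C)C)c1O | intermediate
3 | 1-[5-bromo-3,4-bis(TBSO)-2-hydroxyphenyl]ethan-1-one | CC(=O)c1cc(Br)c(O[Si](C)(C)C(C)(C)C)c(O[Si](C)(C)C(C)(C)C)c1O | intermediate
4 | [4-(TBSO)phenyl]methanol | OCc1ccc(O[Si](C)(C)C(C)(C)C)cc1 | starting material
5 | 1-[5-bromo-3,4-bis(TBSO)-2-{[4-(TBSO)phenyl]methoxy}phenyl]ethan-1-one | CC(=O)c1cc(Br)c(O[Si](C)(C)C(C)(C)C)c(O[Si](C)(C)C(C)(C)C)c1OCc1ccc(O[Si](C)(C)C(C)(C)C)cc1 | intermediate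
6 | 1-[5-bromo-3,4-bis(TBSO)-2-{[4-(TBSO)phenyl]methoxy}phenyl]-4,4,4-trifluorobutane-1,3-dione (formed as its lithium enolate) | O=C(CC(=O)C(F)(F)F)c1cc(Br)c(O[Si](C)(C)C(C)(C)C)c(O[Si](C)(C)C(C)(C)C)c1OCc1ccc(O[Si](C)(C)C(C)(C)C)cc1 | intermediate
7 | 1-[5-bromo-3,4-bis(TBSO)-2-{[4-(TBSO)phenyl]methoxy}phenyl]-2-diazoethan-1-one | [N-]=[N+]=CC(=O)c1cc(Br)c(O[Si](C)(C)C(C)(C)C)c(O[Si](C)(C)C(C)(C)C)c1OCc1ccc(O[Si](C)(C)C(C)(C)C)cc1 | intermediate
8 | (2S)-6-bromo-7,8-bis(TBSO)-2-[4-(TBSO)phenyl]-2,3-dihydro-4H-chromen-4-one | O=C1C[C@@H](c2ccc(O[Si](C)(C)C(C)(C)C)cc2)Oc2c1cc(Br)c(O[Si](C)(C)C(C)(C)C)c2O[Si](C)(C)C(C)(C)C | intermediate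
9 | (2S,4S)-6-bromo-7,8-bis(TBSO)-2-[4-(TBSO)phenyl]-3,4-dihydro-2H-chromen-4-ol (2,4-cis) | O[C@H]1C[C@@H](c2ccc(O[Si](C)(C)C(C)(C)C)cc2)Oc2c1cc(Br)c(O[Si](C)(C)C(C)(C)C)c2O[Si](C)(C)C(C)(C)C | intermediate
10 | (2S)-6-bromo-7,8-bis(TBSO)-2-[4-(TBSO)phenyl]-2H-chromene | C1=C[C@@H](c2ccc(O[Si](C)(C)C(C)(C)C)cc2)Oc2c1cc(Br)c(O[Si](C)(C)C(C)(C)C)c2O[Si](C)(C)C(C)(C)C | intermediate
11 | (2R,3R,4R)-6-bromo-3-iodo-7,8-bis(TBSO)-2-[4-(TBSO)phenyl]chroman-4-yl acetate (iodine trans to the C2 aryl group, acetate trans to iodine) | CC(C)(C)[Si](C)(C)Oc1ccc([C@H]2Oc3c(cc(Br)c(O[Si](C)(C)C(C)(C)C)c3O[Si](C)(C)C(C)(C)C)[C@@H](OC(C)=O)[C@@H]2I)cc1 | intermediate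
12 | (2R,3R,4R)-6-bromo-4-hydroxy-7,8-bis(TBSO)-2-[4-(TBSO)phenyl]chroman-3-yl acetate (all-cis; drawn as the 3-acetate, the 4-acetate regioisomer would converge on the same diol) | CC(C)(C)[Si](C)(C)Oc1ccc([C@H]2Oc3c(cc(Br)c(O[Si](C)(C)C(C)(C)C)c3O[Si](C)(C)C(C)(C)C)[C@@H](O)[C@H]2OC(C)=O)cc1 | intermediate
13 | (2R,3R,4R)-6-bromo-7,8-bis(TBSO)-2-[4-(TBSO)phenyl]chromane-3,4-diol (2,3-cis-3,4-cis) | CC(C)(C)[Si](C)(C)Oc1ccc([C@H]2Oc3c(cc(Br)c(O[Si](C)(C)C(C)(C)C)c3O[Si](C)(C)C(C)(C)C)[C@@H](O)[C@H]2O)cc1 | intermediate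
14 | (2R,3R,4R)-6-bromo-3-iodo-7,8-bis(TBSO)-2-[4-(TBSO)phenyl]chroman-4-yl benzoate | CC(C)(C)[Si](C)(C)Oc1ccc([C@H]2Oc3c(cc(Br)c(O[Si](C)(C)C(C)(C)C)c3O[Si](C)(C)C(C)(C)C)[C@@H](OC(=O)c3ccccc3)[C@@H]2I)cc1 | intermediate
15 | (2R,3S,4S)-6-bromo-7,8-bis(TBSO)-2-[4-(TBSO)phenyl]chromane-3,4-diyl dibenzoate (2,3-cis-3,4-trans) | Brc1cc2c(c(O[Si](C)(C)C(C)(C)C)c1O[Si](C)(C)C(C)(C)C)O[C@H](c1ccc(O[Si](C)(C)C(C)(C)C)cc1)[C@H](OC(=O)c1ccccc1)[C@H]2OC(=O)c1ccccc1 | intermediate
16 | (2R,3R,4S)-6-bromo-7,8-bis(TBSO)-2-[4-(TBSO)phenyl]chromane-3,4-diol (2,3-cis-3,4-trans) | Brc1cc2c(c(O[Si](C)(C)C(C)(C)C)c1O[Si](C)(C)C(C)(C)C)O[C@H](c1ccc(O[Si](C)(C)C(C)(C)C)cc1)[C@H](O)[C@H]2O | intermediate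
17 | (2R,3R,4S)-7,8-bis(TBSO)-2-[4-(TBSO)phenyl]-6-(4,4,5,5-tetramethyl-1,3,2-dioxaborolan-2-yl)chromane-3,4-diol | CC1(C)OB(OC1(C)C)c1cc2c(c(O[Si](C)(C)C(C)(C)C)c1O[Si](C)(C)C(C)(C)C)O[C@H](c1ccc(O[Si](C)(C)C(C)(C)C)cc1)[C@H](O)[C@H]2O | intermediate
18 | (2R,2'R,3R,3'R,4R,4'S)-7,7',8,8'-tetrakis(TBSO)-2,2'-bis[4-(TBSO)phenyl]-[6,6'-bichromane]-3,3',4,4'-tetrol | CC(C)(C)[Si](C)(C)Oc1ccc([C@H]2Oc3c(cc(-c4cc5c(c(O[Si](C)(C)C(C)(C)C)c4O[Si](C)(C)C(C)(C)C)O[C@H](c4ccc(O[Si](C)(C)C(C)(C)C)cc4)[C@H](O)[C@H]5O)c(O[Si](C)(C)C(C)(C)C)c3O[Si](C)(C)C(C)(C)C)[C@@H](O)[C@H]2O)cc1 | intermediate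
19 | (2R,2'R,3R,3'R,4R,4'S)-2,2'-bis(4-hydroxyphenyl)-[6,6'-bichromane]-3,3',4,4',7,7',8,8'-octol | Oc1ccc([C@H]2Oc3c(cc(-c4cc5c(c(O)c4O)O[C@H](c4ccc(O)cc4)[C@H](O)[C@H]5O)c(O)c3O)[C@@H](O)[C@H]2O)cc1 | target

**Step count and risks**

Total step count: 11. Longest linear sequence: 10 steps (steps 1–7, then 9, 10 and 11; step 8 is the parallel branch from 10 that joins at step 10).

Steps most likely to fail:

1. Step 5 (key step). The carbenoid may be captured by the ether oxygen O1, with oxonium ylide formation and benzyl shift to a benzofuranone, and discrimination between the two enantiotopic C2–H bonds may be incomplete. The fallback sets out from 3 and returns at 9. It closes the same C2–C3 bond as an alkene by an intramolecular Wittig reaction on an ester carbonyl. Steglich esterification of 3 with 4-(TBSO)benzoic acid (DCC, DMAP) would give the aryl ester F1. Bromination of its acetyl group with phenyltrimethylammonium tribromide would give the phenacyl bromide F2, and PPh3 would give the phosphonium salt F3. Et3N in warm toluene would form the acyl ylide F4, whose attack on the neighbouring ester carbonyl and loss of phosphine oxide would give the flavone F5. Asymmetric hydrogenation of F5 with a chiral ruthenium N-heterocyclic carbene catalyst (from Ru(cod)(2-methylallyl)2, a chiral imidazolinium salt and KOtBu, H2), followed by NaBH4 to complete carbonyl reduction, would give 9.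

2. Step 8. Electrophilic iodination of the electron-rich rings may compete with addition to the alkene, and ionisation of the benzylic C4–O bond in warm aqueous acetic acid may erode the 3,4-cis relationship. The fallback sets out from 16 and returns at 13. MnO2 in CH2Cl2 would oxidise only the benzylic C4–OH of 16 to the 2,3-cis-3-hydroxyflavanone F6. NaBH4 at −40 °C would then deliver hydride axially, anti to the axial 3-OH, to give the 3,4-cis diol 13.

3. Step 10. Protodeboronation of the electron-rich boronate, homocoupling of 13 by residual diboron and base-induced loss of aryl silyl ethers may occur during the hindered coupling. The fallback sets out from 16 and returns at 18, replacing the basic boron coupling by a neutral Stille coupling. Stannylation of 16 with hexamethylditin and Pd(PPh3)4 in toluene at 100 °C would give the aryl stannane F7. Coupling of F7 with 13 (Pd(PPh3)4, CuI, DMF, 60 °C) would give 18.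

Further compounds
F1 | step 5 | 2-acetyl-4-bromo-5,6-bis(TBSO)phenyl 4-(TBSO)benzoate | CC(=O)c1cc(Br)c(O[Si](C)(C)C(C)(C)C)c(O[Si](C)(C)C(C)(C)C)c1OC(=O)c1ccc(O[Si](C)(C)C(C)(C)C)cc1
F2 | step 5 | 4-bromo-2-(bromoacetyl)-5,6-bis(TBSO)phenyl 4-(TBSO)benzoate | BrCC(=O)c1cc(Br)c(O[Si](C)(C)C(C)(C)C)c(O[Si](C)(C)C(C)(C)C)c1OC(=O)c1ccc(O[Si](C)(C)C(C)(C)C)cc1
F3 | step 5 | {2-[5-bromo-3,4-bis(TBSO)-2-{[4-(TBSO)benzoyl]oxy}phenyl]-2-oxoethyl}triphenylphosphonium bromide | [Br-].O=C(C[P+](c1ccccc1)(c1ccccc1)c1ccccc1)c1cc(Br)c(O[Si](C)(C)C(C)(C)C)c(O[Si](C)(C)C(C)(C)C)c1OC(=O)c1ccc(O[Si](C)(C)C(C)(C)C)cc1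
F4 | step 5 | 4-bromo-5,6-bis(TBSO)-2-[(triphenylphosphoranylidene)acetyl]phenyl 4-(TBSO)benzoate | O=C(C=P(c1ccccc1)(c1ccccc1)c1ccccc1)c1cc(Br)c(O[Si](C)(C)C(C)(C)C)c(O[Si](C)(C)C(C)(C)C)c1OC(=O)c1ccc(O[Si](C)(C)C(C)(C)C)cc1
F5 | step 5 | 6-bromo-7,8-bis(TBSO)-2-[4-(TBSO)phenyl]-4H-chromen-4-one | O=c1cc(-c2ccc(O[Si](C)(C)C(C)(C)C)cc2)oc2c1cc(Br)c(O[Si](C)(C)C(C)(C)C)c2O[Si](C)(C)C(C)(C)C
F6 | step 8 | (2R,3S)-6-bromo-3-hydroxy-7,8-bis(TBSO)-2-[4-(TBSO)phenyl]-2,3-dihydro-4H-chromen-4-one (2,3-cis) | Brc1cc2c(c(O[Si](C)(C)C(C)(C)C)c1O[Si](C)(C)C(C)(C)C)O[C@H](c1ccc(O[Si](C)(C)C(C)(C)C)cc1)[C@H](O)C2=O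
F7 | step 10 | (2R,3R,4S)-7,8-bis(TBSO)-2-[4-(TBSO)phenyl]-6-(trimethylstannyl)chromane-3,4-diol | C[Sn](C)(C)c1cc2c(c(O[Si](C)(C)C(C)(C)C)c1O[Si](C)(C)C(C)(C)C)O[C@H](c1ccc(O[Si](C)(C)C(C)(C)C)cc1)[C@H](O)[C@H]2O
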